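**Retrosynthetic overview** (chain numbering: C1 lactone carbonyl to C12 methyl; tetrahydrofuran = O, C4, C5, C6, C7; pyranone = O, C1–C5)
1. The plan rests on the unit C7(ring O)–C8=C9–C10(OH): an (E)-alkene between the ether carbon C7 of the tetrahydrofuran (C4–O–C7–C6–C5) and the C10 carbinol, which is what a hydroxyl leaves behind when it adds to the far end of a C9–C10 alkenyl epoxide. The tetrahydrofuran is therefore the last ring made, by O4–C7 bond formation on a Pd allyl complex, followed only by C6–O desilylation.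
2. The epoxide precursor 18 is cut at C7=C8 by cross-metathesis into pyranone alkene 10 (C1–C7) and vinyl epoxide 17 (C8–C12).
3. Fragment 10: the pyranone (first ring) comes from Z-olefination and lactonisation on O5. C4, C5 and C6 are C4, C3 and C2 of D-mannose diacetonide 1, whose furanose oxygen singles out O4; its anomeric carbon is methylenated to C7=C8 and its C5–C6 glycol is cleaved to expose C3.
4. Fragment 17: C11 comes from (R)-but-3-en-2-ol; C9 and C10 are set by Sharpless epoxidation of the E-allylic alcohol, followed by oxidation and methylenation.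
5. Ring order: pyranone (step 5), then tetrahydrofuran (step 14).

Key step: step 14

Remark: 2,3:5,6-di-O-isopropylidene-α-D-mannofuranose, (R)-but-3-en-2-ol and (Z)-but-2-ene-1,4-diol are taken as commercial; the C6 hydroxyl is carried through the key step as its triethylsilyl ether and the C11 oxygen as the benzoate of the target.

**Fragment 10 (C1–C7)**

Step 1
Reactants: 1 2,3:5,6-di-O-isopropylidene-α-D-mannofuranose
Product: 2 1,2-dideoxy-3,4:6,7-di-O-isopropylidene-D-manno-hept-1-enitol (free 5-OH, the later C4–OH)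
Conditions: Ph3PCH3Br, KOtBu (2.5 equiv each), THF, 0 °C to reflux
Reagents that add atoms: methyltriphenylphosphonium bromide (as its ylide), C[P+](c1ccccc1)(c1ccccc1)c1ccccc1.[Br-]
Why: Wittig methylenation of the open hydroxy-aldehyde form of the lactol (one equivalent of ylide is spent on the lactol OH) turns the anomeric carbon into C7=C8 and frees the former ring oxygen as the C4 hydroxyl without touching a stereocentre.

Step 2
Reactants: 2 1,2-dideoxy-3,4:6,7-di-O-isopropylidene-D-manno-hept-1-enitol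
Product: 3 1,2-dideoxy-3,4:6,7-di-O-isopropylidene-5-O-(4-methoxybenzyl)-D-manno-hept-1-enitol
Conditions: NaH, PMBCl, Bu4NI (cat.), DMF, 0 °C to rt
Reagents that add atoms: 4-methoxybenzyl chloride, COc1ccc(CCl)cc1
Why: Williamson etherification of the only free hydroxyl blocks O4, which would otherwise close a butenolide in step 5, with a group that is later removed oxidatively beside a silyl ether, an alkene and an enoate.

Step 3
Reactants: 3 1,2-dideoxy-3,4:6,7-di-O-isopropylidene-5-O-(4-methoxybenzyl)-D-manno-hept-1-enitol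
Product: 5 5,6-dideoxy-3,4-O-isopropylidene-2-O-(4-methoxybenzyl)-D-arabino-hex-5-enose, via terminal diol 4 (not isolated)
Conditions: H5IO6 (1.5 equiv), EtOAc, rt; filtered, concentrated and used at once
Reagents that add atoms: none
Why: Periodic acid hydrolyses the less hindered terminal dioxolane and cleaves the freed 1,2-diol in the same pot (Malaprade glycol cleavage), which exposes C3 as the aldehyde while the internal acetonide, the PMB ether and the C4 stereocentre should stay intact.

Step 4
Reactants: 5 5,6-dideoxy-3,4-O-isopropylidene-2-O-(4-methoxybenzyl)-D-arabino-hex-5-enose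
Product: 6 methyl (Z)-2,3,7,8-tetradeoxy-5,6-O-isopropylidene-4-O-(4-methoxybenzyl)-D-arabino-octa-2,7-dienonate
Conditions: (CF3CH2O)2P(O)CH2CO2Me, KN(SiMe3)2, 18-crown-6, THF, −78 °C
Reagents that add atoms: methyl bis(2,2,2-trifluoroethyl)phosphonoacetate, COC(=O)CP(=O)(OCC(F)(F)F)OCC(F)(F)F
Why: Still–Gennari olefination, in which the electron-poor phosphonate eliminates fast from the kinetic adduct, should give the (2Z)-enoate needed for lactonisation, and the low temperature guards the α-alkoxy aldehyde against epimerisation at C4.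

Step 5
Reactants: 6 methyl (Z)-2,3,7,8-tetradeoxy-5,6-O-isopropylidene-4-O-(4-methoxybenzyl)-D-arabino-octa-2,7-dienonate
Product: 8 (5R,6R)-6-[(1R)-1-hydroxyprop-2-en-1-yl]-5-[(4-methoxybenzyl)oxy]-5,6-dihydro-2H-pyran-2-one, via dihydroxy Z-enoate 7 (not isolated)
Conditions: TsOH·H2O (0.2 equiv), MeOH–H2O (10:1), 40 °C; then toluene, 60 °C with removal of MeOH
Reagents that add atoms: none
Why: Acid hydrolysis of the acetonide frees O5 and O6, and the Z-enoate then lactonises (intramolecular transesterification) only through O5 to the six-membered ring, because O6 would need a seven-membered ring and O4 is etherified.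

Step 6
Reactants: 8 (5R,6R)-6-[(1R)-1-hydroxyprop-2-en-1-yl]-5-[(4-methoxybenzyl)oxy]-5,6-dihydro-2H-pyran-2-one
Product: 9 (5R,6S)-5-[(4-methoxybenzyl)oxy]-6-[(1R)-1-(triethylsilyloxy)prop-2-en-1-yl]-5,6-dihydro-2H-pyran-2-one
Conditions: TESOTf, 2,6-lutidine, CH2Cl2, −78 °C
Reagents that add atoms: triethylsilyl trifluoromethanesulfonate, CC[Si](CC)(CC)OS(=O)(=O)C(F)(F)F
Why: Silylation of the only free hydroxyl with a silyl triflate and a hindered base avoids an alkoxide and hence oxa-Michael addition of O6 to C3, and it masks O6 for the key step.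

Step 7
Reactants: 9 (5R,6S)-5-[(4-methoxybenzyl)oxy]-6-[(1R)-1-(triethylsilyloxy)prop-2-en-1-yl]-5,6-dihydro-2H-pyran-2-one
Product: 10 (5R,6S)-5-hydroxy-6-[(1R)-1-(triethylsilyloxy)prop-2-en-1-yl]-5,6-dihydro-2H-pyran-2-one
Conditions: DDQ, CH2Cl2–pH 7 phosphate buffer (10:1), 0 °C
Reagents that add atoms: none
Why: Oxidative cleavage of the electron-rich benzyl ether by DDQ (hydride abstraction to the oxocarbenium ion, then hydrolysis) at buffered pH should free the C4 hydroxyl while the triethylsilyl ether, the terminal alkene and the enoate survive.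

**Fragment 17 (C8–C12)**

Step 8
Reactants: 11 (R)-but-3-en-2-ol
Product: 12 (R)-but-3-en-2-yl benzoate
Conditions: BzCl, pyridine, DMAP (cat.), CH2Cl2, 0 °C to rt
Reagents that add atoms: benzoyl chloride, O=C(Cl)c1ccccc1
Why: DMAP-catalysed acylation installs the C11 benzoate of the target at the outset with retention, since the C–O bond at the stereocentre is not broken.

Step 9
Reactants: 12 (R)-but-3-en-2-yl benzoate; 13 (Z)-but-2-ene-1,4-diol (3 equiv)
Product: 14 (2R,3E)-5-hydroxypent-3-en-2-yl benzoate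
Conditions: second-generation Grubbs catalyst RuCl2(=CHPh)(H2IMes)(PCy3) (3 mol%), CH2Cl2, 40 °C
Reagents that add atoms: none
Why: Olefin cross-metathesis between a fast-exchanging primary allylic alcohol donor and a slowly homodimerising secondary allylic ester should give the cross product selectively, with the E alkene favoured thermodynamically; any Z isomer is removed by chromatography here or after step 10.

Step 10
Reactants: 14 (2R,3E)-5-hydroxypent-3-en-2-yl benzoate
Product: 15 (R)-1-[(2R,3R)-3-(hydroxymethyl)oxiran-2-yl]ethyl benzoate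
Conditions: Ti(OiPr)4, D-(−)-diisopropyl tartrate, tBuOOH, 4 Å MS, CH2Cl2, −20 °C
Reagents that add atoms: tert-butyl hydroperoxide, CC(C)(C)OO
Why: Sharpless asymmetric epoxidation delivers oxygen to one alkene face under reagent control through the titanium tartrate bound to the primary allylic alcohol, D-(−)-tartrate giving the (2R,3R)-oxirane (C9 R, C10 R) and the E geometry giving the trans epoxide.

Step 11
Reactants: 15 (R)-1-[(2R,3R)-3-(hydroxymethyl)oxiran-2-yl]ethyl benzoate
Product: 16 (R)-1-[(2R,3S)-3-formyloxiran-2-yl]ethyl benzoate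
Conditions: PhI(OAc)2, TEMPO (10 mol%), CH2Cl2, rt; used crude
Reagents that add atoms: none
Why: TEMPO-catalysed oxidation through the oxoammonium ion stops at the aldehyde under near-neutral conditions that spare the epoxide and the ester and should not epimerise C9.

Step 12
Reactants: 16 (R)-1-[(2R,3S)-3-formyloxiran-2-yl]ethyl benzoate
Product: 17 (R)-1-[(2R,3R)-3-ethenyloxiran-2-yl]ethyl benzoate
Conditions: Ph3PCH3Br, KN(SiMe3)2, THF, −78 to 0 °C
Reagents that add atoms: methyltriphenylphosphonium bromide (as its ylide), C[P+](c1ccccc1)(c1ccccc1)c1ccccc1.[Br-]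
Why: Wittig methylenation with a slight excess of non-stabilised ylide at low temperature is far faster at the aldehyde than at the benzoate and leaves the epoxide stereocentres alone.

**Coupling, key step and end game**

Step 13
Reactants: 10 (5R,6S)-5-hydroxy-6-[(1R)-1-(triethylsilyloxy)prop-2-en-1-yl]-5,6-dihydro-2H-pyran-2-one; 17 (R)-1-[(2R,3R)-3-ethenyloxiran-2-yl]ethyl benzoate (3 equiv)
Product: 18 (R)-1-[(2R,3R)-3-{(1E,3R)-3-[(2S,3R)-3-hydroxy-6-oxo-3,6-dihydro-2H-pyran-2-yl]-3-(triethylsilyloxy)prop-1-en-1-yl}oxiran-2-yl]ethyl benzoate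
Conditions: second-generation Hoveyda–Grubbs catalyst RuCl2(=CH-C6H4-2-OiPr)(H2IMes) (10 mol%), CH2Cl2, 40 °C
Reagents that add atoms: none
Why: Olefin cross-metathesis joins C7 to C8 with loss of ethylene; both terminal alkenes are branched at the allylic carbon and so homodimerise slowly, the excess of 17 drives the cross product, the E alkene should form as the thermodynamic isomer, and the conjugated ring alkene of the lactone is inert.

Step 14
Reactants: 18 (R)-1-[(2R,3R)-3-{(1E,3R)-3-[(2S,3R)-3-hydroxy-6-oxo-3,6-dihydro-2H-pyran-2-yl]-3-(triethylsilyloxy)prop-1-en-1-yl}oxiran-2-yl]ethyl benzoate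
Product: 19 (2R,3S,4E)-3-hydroxy-5-[(2S,3R,3aS,7aR)-5-oxo-3-(triethylsilyloxy)-2,3,3a,7a-tetrahydro-5H-furo[3,2-b]pyran-2-yl]pent-4-en-2-yl benzoate
Conditions: Pd(PPh3)4 (10 mol%), degassed THF, 0 °C to rt
Reagents that add atoms: none
Why: Zerovalent palladium binds C7=C8 on the face opposite the C9–O bond and ionises the allylic epoxide with inversion at C9 to a zwitterion made of a syn,syn-1,3-disubstituted (π-allyl)Pd(PPh3)2 cation (C7–C8–C9) and the C10 alkoxide; the alkoxide takes the proton of the C4 hydroxyl and O4 then adds to C7 anti to palladium, which releases the catalyst. The closest known reaction type is the Pd-catalysed cycloetherification of hydroxy alkenyl epoxides to 2-alkenyl tetrahydrofurans, an intramolecular Tsuji–Trost allylic etherification. The tetrahydrofuran (O–C4–C5–C6–C7) closes in a 5-exo mode with the allyl unit outside the ring, the alternative attack at C9 needing a seven-membered ring. C7 is the only new stereocentre and is set (S) by double inversion, so that O4 enters on the face from which the epoxide oxygen of the (9R) carbon left and the all-cis ring results, while the syn,syn allyl geometry fixes the 8E alkene and C10 keeps its configuration because its C–O bond is never broken. The step needs O4 to react in preference to O6 and O10, which the triethylsilyl ether on O6 and ring size secure, and it needs ring closure to outrun π–σ–π isomerisation and palladium exchange of the allyl complex, which the substituents at both allyl termini, the low temperature and the modest catalyst loading should secure.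

Step 15
Reactants: 19 (2R,3S,4E)-3-hydroxy-5-[(2S,3R,3aS,7aR)-5-oxo-3-(triethylsilyloxy)-2,3,3a,7a-tetrahydro-5H-furo[3,2-b]pyran-2-yl]pent-4-en-2-yl benzoate
Product: 20 (2R,3S,4E)-3-hydroxy-5-[(2S,3R,3aR,7aR)-3-hydroxy-5-oxo-2,3,3a,7a-tetrahydro-5H-furo[3,2-b]pyran-2-yl]pent-4-en-2-yl benzoate (target)
Conditions: HF·pyridine, pyridine, THF, 0 °C to rt
Reagents that add atoms: none
Why: Buffered fluoride cleavage of the secondary triethylsilyl ether is mildly acidic, so the benzoate should neither hydrolyse nor shift to O10 and the unsaturated lactone should stay closed.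

**Compound list**
1 | 2,3:5,6-di-O-isopropylidene-α-D-mannofuranose | O[C@H]1O[C@H]([C@H]2COC(C)(C)O2)[C@@H]2OC(C)(C)O[C@H]12 | starting material
2 | 1,2-dideoxy-3,4:6,7-di-O-isopropylidene-D-manno-hept-1-enitol | C=C[C@H]1OC(C)(C)O[C@H]1[C@H](O)[C@H]1COC(C)(C)O1 | intermediate
3 | 1,2-dideoxy-3,4:6,7-di-O-isopropylidene-5-O-(4-methoxybenzyl)-D-manno-hept-1-enitol | C=C[C@H]1OC(C)(C)O[C@H]1[C@H](OCc2ccc(OC)cc2)[C@H]1COC(C)(C)O1 | intermediate
4 | 1,2-dideoxy-3,4-O-isopropylidene-5-O-(4-methoxybenzyl)-D-manno-hept-1-enitol (6,7-diol) | C=C[C@H]1OC(C)(C)O[C@H]1[C@H](OCc2ccc(OC)cc2)[C@H](O)CO | intermediate (not isolated)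
5 | 5,6-dideoxy-3,4-O-isopropylidene-2-O-(4-methoxybenzyl)-D-arabino-hex-5-enose | C=C[C@H]1OC(C)(C)O[C@H]1[C@H](OCc2ccc(OC)cc2)C=O | intermediate
6 | methyl (Z)-2,3,7,8-tetradeoxy-5,6-O-isopropylidene-4-O-(4-methoxybenzyl)-D-arabino-octa-2,7-dienonate | C=C[C@H]1OC(C)(C)O[C@H]1[C@H](OCc2ccc(OC)cc2)/C=C\C(=O)OC | intermediate
7 | methyl (Z)-2,3,7,8-tetradeoxy-4-O-(4-methoxybenzyl)-D-arabino-octa-2,7-dienonate (5,6-diol) | C=C[C@@H](O)[C@@H](O)[C@H](OCc1ccc(OC)cc1)/C=C\C(=O)OC | intermediate (not isolated)
8 | (5R,6R)-6-[(1R)-1-hydroxyprop-2-en-1-yl]-5-[(4-methoxybenzyl)oxy]-5,6-dihydro-2H-pyran-2-one | C=C[C@@H](O)[C@H]1OC(=O)C=C[C@H]1OCc2ccc(OC)cc2 | intermediate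
9 | (5R,6S)-5-[(4-methoxybenzyl)oxy]-6-[(1R)-1-(triethylsilyloxy)prop-2-en-1-yl]-5,6-dihydro-2H-pyran-2-one | C=C[C@@H](O[Si](CC)(CC)CC)[C@H]1OC(=O)C=C[C@H]1OCc2ccc(OC)cc2 | intermediate
10 | (5R,6S)-5-hydroxy-6-[(1R)-1-(triethylsilyloxy)prop-2-en-1-yl]-5,6-dihydro-2H-pyran-2-one | C=C[C@@H](O[Si](CC)(CC)CC)[C@H]1OC(=O)C=C[C@H]1O | intermediate
11 | (R)-but-3-en-2-ol | C[C@@H](O)C=C | starting material
12 | (R)-but-3-en-2-yl benzoate | C[C@@H](OC(=O)c1ccccc1)C=C | intermediate
13 | (Z)-but-2-ene-1,4-diol | OC/C=C\CO | starting material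
14 | (2R,3E)-5-hydroxypent-3-en-2-yl benzoate | C[C@@H](OC(=O)c1ccccc1)/C=C/CO | intermediate
15 | (R)-1-[(2R,3R)-3-(hydroxymethyl)oxiran-2-yl]ethyl benzoate | C[C@@H](OC(=O)c1ccccc1)[C@H]1O[C@@H]1CO | intermediate
16 | (R)-1-[(2R,3S)-3-formyloxiran-2-yl]ethyl benzoate | C[C@@H](OC(=O)c1ccccc1)[C@H]1O[C@@H]1C=O | intermediate
17 | (R)-1-[(2R,3R)-3-ethenyloxiran-2-yl]ethyl benzoate | C[C@@H](OC(=O)c1ccccc1)[C@H]1O[C@@H]1C=C | intermediate
18 | (R)-1-[(2R,3R)-3-{(1E,3R)-3-[(2S,3R)-3-hydroxy-6-oxo-3,6-dihydro-2H-pyran-2-yl]-3-(triethylsilyloxy)prop-1-en-1-yl}oxiran-2-yl]ethyl benzoate (cyclisation precursor) | C[C@@H](OC(=O)c1ccccc1)[C@H]3O[C@@H]3/C=C/[C@@H](O[Si](CC)(CC)CC)[C@H]2OC(=O)C=C[C@H]2O | intermediate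
19 | (2R,3S,4E)-3-hydroxy-5-[(2S,3R,3aS,7aR)-5-oxo-3-(triethylsilyloxy)-2,3,3a,7a-tetrahydro-5H-furo[3,2-b]pyran-2-yl]pent-4-en-2-yl benzoate (C6 triethylsilyl ether of the target) | C[C@@H](OC(=O)c1ccccc1)[C@@H](O)/C=C/[C@@H]1O[C@@H]2C=CC(=O)O[C@@H]2[C@@H]1O[Si](CC)(CC)CC | intermediate
20 | (2R,3S,4E)-3-hydroxy-5-[(2S,3R,3aR,7aR)-3-hydroxy-5-oxo-2,3,3a,7a-tetrahydro-5H-furo[3,2-b]pyran-2-yl]pent-4-en-2-yl benzoate | C[C@@H](OC(=O)c1ccccc1)[C@@H](O)/C=C/[C@@H]1O[C@@H]2C=CC(=O)O[C@@H]2[C@@H]1O | target

**Count**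
Total steps: 15 (steps 1–7 for fragment 10, steps 8–12 for fragment 17, steps 13–15 after convergence).
Longest linear sequence: 10 steps (steps 1–7, then 13, 14, 15).

**Steps most likely to fail**

1. Step 14. The transient C10 alkoxide sits next to the C11 benzoate, so a 1,2-benzoyl shift from O11 to O10 may compete with ring closure; syn/anti isomerisation of the allyl complex would also erode the transfer of configuration to C7. Fallback, from 17 back to 20: the benzoate is kept out of the cyclisation and installed afterwards. Methanolysis of 17 (K2CO3, MeOH, 0 °C) would give (R)-1-[(2R,3R)-3-ethenyloxiran-2-yl]ethanol F1, and NaH, PMBBr, Bu4NI in THF at 0 °C (aprotic, to hold back Payne equilibration) would give (2R,3R)-2-ethenyl-3-[(R)-1-(4-methoxybenzyloxy)ethyl]oxirane F2. Cross-metathesis of F2 with 10 as in step 13 would give the C11 4-methoxybenzyl ether analogue of the precursor F3, and Pd(PPh3)4 in THF would close it as in step 14 to the C11 4-methoxybenzyl ether of the bicyclic C10 alcohol F4, in which no acyl group can migrate. TESOTf and 2,6-lutidine would then give the C6,C10 bis(triethylsilyl) ether F5, buffered DDQ the C11 alcohol F6, and BzCl, pyridine and DMAP the bis(triethylsilyl) ether of the target F7. HF·pyridine would remove both silyl groups to give 20.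

2. Step 13. Metathesis between two alkenes that are both branched at the allylic carbon, one of them a bulky silyl ether, may be slow enough for catalyst decay and homodimerisation of 17 to take over. Fallback, from 8 back to 18: the coupling is moved to the free allylic carbinol, a more reactive metathesis partner, and the protecting-group steps follow it. Cross-metathesis of 8 with 17 (second-generation Hoveyda–Grubbs catalyst, CH2Cl2, 40 °C) would give the C6 hydroxy C4 4-methoxybenzyl ether epoxide F8. TESCl and imidazole in DMF at 0 °C (no silyl triflate, which would open the epoxide) would give its triethylsilyl ether F9, and buffered DDQ as in step 7 would free the C4 hydroxyl to give 18.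

3. Step 9. Incomplete E selectivity in the metathesis would carry a Z-allylic alcohol into the epoxidation and end in a cis-epoxide. Fallback, from 12 back to 14: the alkene is built by olefination instead of metathesis. Ozonolysis of 12 (O3, CH2Cl2, −78 °C; PPh3) would give (R)-1-oxopropan-2-yl benzoate F10, and Wittig reaction with the stabilised ylide Ph3P=CHCHO in toluene at rt would give (2R,3E)-5-oxopent-3-en-2-yl benzoate F11. Luche reduction (NaBH4, CeCl3·7H2O, MeOH, −40 °C) would reduce the aldehyde beside the benzoate and give 14.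

Further compounds
F1 | step 14 | (R)-1-[(2R,3R)-3-ethenyloxiran-2-yl]ethanol | C[C@@H](O)[C@H]1O[C@@H]1C=C
F2 | step 14 | (2R,3R)-2-ethenyl-3-[(R)-1-(4-methoxybenzyloxy)ethyl]oxirane | C[C@@H](OCc1ccc(OC)cc1)[C@H]2O[C@@H]2C=C
F3 | step 14 | C11 4-methoxybenzyl ether analogue of precursor 18 | C[C@@H](OCc1ccc(OC)cc1)[C@H]3O[C@@H]3/C=C/[C@@H](O[Si](CC)(CC)CC)[C@H]2OC(=O)C=C[C@H]2O
F4 | step 14 | C11 4-methoxybenzyl ether of the bicyclic C10 alcohol (C6 triethylsilyl ether) | C[C@@H](OCc1ccc(OC)cc1)[C@@H](O)/C=C/[C@@H]1O[C@@H]2C=CC(=O)O[C@@H]2[C@@H]1O[Si](CC)(CC)CC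
F5 | step 14 | C6,C10 bis(triethylsilyl) ether with C11 4-methoxybenzyl ether | C[C@@H](OCc1ccc(OC)cc1)[C@@H](O[Si](CC)(CC)CC)/C=C/[C@@H]1O[C@@H]2C=CC(=O)O[C@@H]2[C@@H]1O[Si](CC)(CC)CC
F6 | step 14 | C6,C10 bis(triethylsilyl) ether C11 alcohol | C[C@@H](O)[C@@H](O[Si](CC)(CC)CC)/C=C/[C@@H]1O[C@@H]2C=CC(=O)O[C@@H]2[C@@H]1O[Si](CC)(CC)CC
F7 | step 14 | C6,C10 bis(triethylsilyl) ether of the target | C[C@@H](OC(=O)c1ccccc1)[C@@H](O[Si](CC)(CC)CC)/C=C/[C@@H]1O[C@@H]2C=CC(=O)O[C@@H]2[C@@H]1O[Si](CC)(CC)CC
F8 | step 13 | C6 hydroxy C4 4-methoxybenzyl ether epoxide (cross-metathesis product of 8 and 17) | C[C@@H](OC(=O)c1ccccc1)[C@H]3O[C@@H]3/C=C/[C@@H](O)[C@H]2OC(=O)C=C[C@H]2OCc4ccc(OC)cc4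
F9 | step 13 | C6 triethylsilyl ether of F8 | C[C@@H](OC(=O)c1ccccc1)[C@H]3O[C@@H]3/C=C/[C@@H](O[Si](CC)(CC)CC)[C@H]2OC(=O)C=C[C@H]2OCc4ccc(OC)cc4
F10 | step 9 | (R)-1-oxopropan-2-yl benzoate | C[C@@H](OC(=O)c1ccccc1)C=O
F11 | step 9 | (2R,3E)-5-oxopent-3-en-2-yl benzoate | C[C@@H](OC(=O)c1ccccc1)/C=C/C=O
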